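**Retrosynthetic overview**
1. C7–OMe and free C6–OH: made last, by a stereoretentive palladium/borate methoxy-opening of a (6R,7R)-vinyl oxirane (C–O bond, key step).
2. Oxirane: hydroxyl-directed Sharpless epoxidation of a (5R)-dienyl carbinol (C–O bonds set C6 and C7).
3. Lactone: O-acryloylation of C5–OH, then ring-closing metathesis.
4. C5 carbinol: catalytic asymmetric allylboration of a dienal, which comes from an enal by formyl-Wittig homologation.
5. C8=C9 and the C10/C11 diacetate: Perlin hydrolysis of 3,4-di-O-acetyl-L-rhamnal. Ring order: oxirane (step 5), dihydropyranone (step 7), oxirane opened (step 8).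

Assumption: 3,4-di-O-acetyl-L-rhamnal (also sold as 3,4-di-O-acetyl-6-deoxy-L-glucal) is taken as a commercial starting material. Locants C1–C12 in the Why lines run from the lactone carbonyl to the terminal methyl of the target.

Step 1
Reactants: 1 3,4-di-O-acetyl-L-rhamnal
Product: 2 (2S,3R,4E)-2-hydroxy-6-oxohex-4-en-3-yl acetate
Conditions: HgSO4 (2 mol %), 5 mM aq H2SO4, 1,4-dioxane, rt, 3 h
Reagents that add atoms: water, O
Why: Perlin hydrolysis: HgSO4-catalysed hydration of the enol ether opens the pyran to the 2-deoxy aldehyde and E1cB loss of the C3 acetate gives the (E)-enal, leaving untouched the two sugar centres that become C10 (R) and C11 (S).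

Step 2
Reactants: 2 (2S,3R,4E)-2-hydroxy-6-oxohex-4-en-3-yl acetate
Product: 3 (2S,3R,4E)-6-oxohex-4-ene-2,3-diyl diacetate
Conditions: Ac2O, pyridine, 0 °C, 2 h
Reagents that add atoms: acetic anhydride, CC(=O)OC(C)=O
Why: Routine O-acetylation of the secondary alcohol under mild base; no stereocentre is touched.

Step 3
Reactants: 3 (2S,3R,4E)-6-oxohex-4-ene-2,3-diyl diacetate; 4 (triphenylphosphoranylidene)acetaldehyde
Product: 5 (2S,3R,4E,6E)-8-oxoocta-4,6-diene-2,3-diyl diacetate
Conditions: 4 (1.1 equiv), toluene, 80 °C, 12 h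
Reagents that add atoms: none
Why: Wittig olefination with a stabilised formyl ylide is (E)-selective, and the dienal product is a poorer electrophile than the enal, so a single two-carbon homologation dominates.

Step 4
Reactants: 5 (2S,3R,4E,6E)-8-oxoocta-4,6-diene-2,3-diyl diacetate; 6 2-allyl-4,4,5,5-tetramethyl-1,3,2-dioxaborolane
Product: 8 (2S,3R,4E,6E,8R)-8-hydroxyundeca-4,6,10-triene-2,3-diyl diacetate, via O-pinacolboryl ether 7 (not isolated)
Conditions: (R)-TRIP [(R)-3,3'-bis(2,4,6-triisopropylphenyl)-1,1'-binaphthyl-2,2'-diyl hydrogen phosphate] (5 mol %), 4 Å MS, toluene, −30 °C; aq NaHCO3 work-up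
Reagents that add atoms: none
Why: Chiral phosphoric acid-catalysed allylboration through a chair six-membered transition state in which the acid binds a boronate oxygen and the formyl hydrogen; the (R)-catalyst sends allyl to the Re face of the dienal, as it does for benzaldehyde and cinnamaldehyde, setting C5 (R).

Step 5
Reactants: 8 (2S,3R,4E,6E,8R)-8-hydroxyundeca-4,6,10-triene-2,3-diyl diacetate
Product: 9 (2S,3R,4E)-5-{(2R,3R)-3-[(1R)-1-hydroxybut-3-en-1-yl]oxiran-2-yl}pent-4-ene-2,3-diyl diacetate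
Conditions: Ti(OiPr)4 (20 mol %), D-(−)-diisopropyl tartrate (24 mol %), t-BuOOH (2 equiv, decane), 4 Å MS, CH2Cl2, −20 °C
Reagents that add atoms: tert-butyl hydroperoxide, CC(C)(C)OO
Why: Sharpless asymmetric epoxidation in its matched, kinetic-resolution-type mode: the titanium–tartrate peroxide bound to the C5 hydroxyl oxidises only the allylic C6=C7 alkene, and D-(−)-tartrate with the (5R)-carbinol is the fast, erythro-selective pairing that sets C6 (R) and C7 (R) while any 5-epimer from step 4 is left behind.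

Step 6
Reactants: 9 (2S,3R,4E)-5-{(2R,3R)-3-[(1R)-1-hydroxybut-3-en-1-yl]oxiran-2-yl}pent-4-ene-2,3-diyl diacetate; 10 acryloyl chloride
Product: 11 (1R)-1-{(2R,3R)-3-[(1E,3R,4S)-3,4-diacetoxypent-1-en-1-yl]oxiran-2-yl}but-3-en-1-yl prop-2-enoate
Conditions: iPr2NEt (2 equiv), DMAP (cat.), CH2Cl2, −20 → 0 °C
Reagents that add atoms: none
Why: Standard O-acylation of the secondary alcohol with a non-nucleophilic base; the C5–O bond is not broken, so configuration is kept and the oxirane survives the buffered medium.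

Step 7
Reactants: 11 (1R)-1-{(2R,3R)-3-[(1E,3R,4S)-3,4-diacetoxypent-1-en-1-yl]oxiran-2-yl}but-3-en-1-yl prop-2-enoate
Product: 12 (2S,3R,4E)-5-{(2R,3R)-3-[(2R)-6-oxo-3,6-dihydro-2H-pyran-2-yl]oxiran-2-yl}pent-4-ene-2,3-diyl diacetate
Conditions: second-generation Grubbs catalyst RuCl2(=CHPh)(PCy3)(H2IMes) (5 mol %), CH2Cl2 (5 mM), 40 °C
Reagents that add atoms: none
Why: Ring-closing metathesis of the acrylate with the terminal allyl alkene closes the six-membered α,β-unsaturated lactone with loss of ethylene, while the hindered 1,2-disubstituted C8=C9 alkene between oxirane and acetoxy carbons stays out of the cycle.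

Step 8
Reactants: 12 (2S,3R,4E)-5-{(2R,3R)-3-[(2R)-6-oxo-3,6-dihydro-2H-pyran-2-yl]oxiran-2-yl}pent-4-ene-2,3-diyl diacetate
Product: 14 (2S,3R,4E,6R,7R)-7-hydroxy-6-methoxy-7-[(2R)-6-oxo-3,6-dihydro-2H-pyran-2-yl]hept-4-ene-2,3-diyl diacetate, via dimethyl borate ester 13 (not isolated)
Conditions: Pd(PPh3)4 (5 mol %), B(OMe)3 (2 equiv), THF, 0 °C → rt; pH 7 phosphate buffer
Reagents that add atoms: trimethyl borate, COB(OC)OC
Why: Proposed new method: zerovalent palladium ionises the vinyl oxirane with inversion at C7 to a syn,syn-(π-allyl)palladium alkoxide, the C6 alkoxide is captured by B(OMe)3 as a borate that hands one methoxide to C7 through a five-membered transition state on the face opposite palladium (second inversion, net retention, C7 = R, E-alkene kept, C6–OH freed on hydrolysis), delivery to C9 is disfavoured by the seven-membered geometry and the adjacent C10 acetoxy group, and the C10 allylic acetate should be spared because its ionisation is slower, reversible and not coupled to borate formation; the closest known reactions are the palladium/trialkyl borate double-inversion alkoxy substitution of γ,δ-epoxy-α,β-unsaturated esters and the palladium/borane-cocatalysed 1,2-addition of alcohols to butadiene monoepoxide, neither shown on a non-conjugated, 1,2-disubstituted vinyl oxirane carrying a bystander allylic acetate and an enoate lactone.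

**Compound list**
1 | 3,4-di-O-acetyl-L-rhamnal, (2S,3S,4S)-2-methyl-3,4-dihydro-2H-pyran-3,4-diyl diacetate | C[C@@H]1OC=C[C@H](OC(C)=O)[C@H]1OC(C)=O | starting material
2 | (2S,3R,4E)-2-hydroxy-6-oxohex-4-en-3-yl acetate | O=C/C=C/[C@@H](OC(C)=O)[C@H](C)O | intermediate
3 | (2S,3R,4E)-6-oxohex-4-ene-2,3-diyl diacetate | O=C/C=C/[C@@H](OC(C)=O)[C@H](C)OC(C)=O | intermediate
4 | (triphenylphosphoranylidene)acetaldehyde | O=CC=P(c1ccccc1)(c1ccccc1)c1ccccc1 | starting material
5 | (2S,3R,4E,6E)-8-oxoocta-4,6-diene-2,3-diyl diacetate | O=C/C=C/C=C/[C@@H](OC(C)=O)[C@H](C)OC(C)=O | intermediate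
6 | 2-allyl-4,4,5,5-tetramethyl-1,3,2-dioxaborolane (allylboronic acid pinacol ester) | C=CCB1OC(C)(C)C(C)(C)O1 | starting material
7 | (2S,3R,4E,6E,8R)-8-[(4,4,5,5-tetramethyl-1,3,2-dioxaborolan-2-yl)oxy]undeca-4,6,10-triene-2,3-diyl diacetate | C=CC[C@@H](OB1OC(C)(C)C(C)(C)O1)/C=C/C=C/[C@@H](OC(C)=O)[C@H](C)OC(C)=O | intermediate (not isolated)
8 | (2S,3R,4E,6E,8R)-8-hydroxyundeca-4,6,10-triene-2,3-diyl diacetate | C=CC[C@@H](O)/C=C/C=C/[C@@H](OC(C)=O)[C@H](C)OC(C)=O | intermediate
9 | (2S,3R,4E)-5-{(2R,3R)-3-[(1R)-1-hydroxybut-3-en-1-yl]oxiran-2-yl}pent-4-ene-2,3-diyl diacetate (trans-oxirane) | C=CC[C@@H](O)[C@H]1O[C@@H]1/C=C/[C@@H](OC(C)=O)[C@H](C)OC(C)=O | intermediate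
10 | acryloyl chloride | C=CC(=O)Cl | starting material
11 | (1R)-1-{(2R,3R)-3-[(1E,3R,4S)-3,4-diacetoxypent-1-en-1-yl]oxiran-2-yl}but-3-en-1-yl prop-2-enoate | C=CC[C@@H](OC(=O)C=C)[C@H]1O[C@@H]1/C=C/[C@@H](OC(C)=O)[C@H](C)OC(C)=O | intermediate
12 | (2S,3R,4E)-5-{(2R,3R)-3-[(2R)-6-oxo-3,6-dihydro-2H-pyran-2-yl]oxiran-2-yl}pent-4-ene-2,3-diyl diacetate | O=C1C=CC[C@@H](O1)[C@H]2O[C@@H]2/C=C/[C@@H](OC(C)=O)[C@H](C)OC(C)=O | intermediate
13 | (2S,3R,4E,6R,7R)-7-[(dimethoxyboranyl)oxy]-6-methoxy-7-[(2R)-6-oxo-3,6-dihydro-2H-pyran-2-yl]hept-4-ene-2,3-diyl diacetate | CO[C@H](/C=C/[C@@H](OC(C)=O)[C@H](C)OC(C)=O)[C@H](OB(OC)OC)[C@H]1CC=CC(=O)O1 | intermediate (not isolated)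
14 | (2S,3R,4E,6R,7R)-7-hydroxy-6-methoxy-7-[(2R)-6-oxo-3,6-dihydro-2H-pyran-2-yl]hept-4-ene-2,3-diyl diacetate (CNP0375023.4) | CO[C@H](/C=C/[C@@H](OC(C)=O)[C@H](C)OC(C)=O)[C@H](O)[C@H]1CC=CC(=O)O1 | target

**Step count and risks**
Total steps: 8. Longest linear sequence: 8 (1 → 14).

Steps most likely to fail:

Step 8 (the proposed new step). The risks are competing ionisation of the C10 allylic acetate, palladium-catalysed isomerisation of the vinyl oxirane to a dienol or enone, and oxa-Michael closure of the C6 alkoxide onto the lactone. The fallback uses only known chemistry, sets out from 3 and comes back at 14. Enal 3 is treated at −78 °C with the (Z)-γ-(methoxymethoxy)allyl-diisopinocampheylborane made from allyl methoxymethyl ether, s-BuLi, (−)-Ipc2BOMe and BF3·OEt2 (Brown alkoxyallylboration, Si-face addition, ethanolamine work-up) to give the syn monoprotected diol (2S,3R,4E,6R,7R)-6-hydroxy-7-(methoxymethoxy)nona-4,8-diene-2,3-diyl diacetate F1. The free hydroxyl (the future C7 oxygen) is methylated with Me3OBF4 and 1,8-bis(dimethylamino)naphthalene in CH2Cl2 to give (2S,3R,4E,6R,7R)-6-methoxy-7-(methoxymethoxy)nona-4,8-diene-2,3-diyl diacetate F2. ZnBr2 and n-PrSH in CH2Cl2 remove the methoxymethyl group to give the allylic alcohol (2S,3R,4E,6R,7R)-7-hydroxy-6-methoxynona-4,8-diene-2,3-diyl diacetate F3. Matched Sharpless epoxidation of the terminal vinyl group (Ti(OiPr)4, L-(+)-diisopropyl tartrate, t-BuOOH, −20 °C, erythro) gives (2S,3R,4E,6R,7S)-7-hydroxy-6-methoxy-7-[(2R)-oxiran-2-yl]hept-4-ene-2,3-diyl diacetate F4. Its terminal oxirane carbon is opened by lithiated ethyl propiolate with BF3·OEt2 at −78 °C to give ethyl (5R,6R,7R,8E,10R,11S)-10,11-diacetoxy-5,6-dihydroxy-7-methoxydodec-8-en-2-ynoate F5. Semihydrogenation over Pd/CaCO3 poisoned with Pb(OAc)2, with quinoline, gives ethyl (2Z,5R,6R,7R,8E,10R,11S)-10,11-diacetoxy-5,6-dihydroxy-7-methoxydodeca-2,8-dienoate F6, which lactonises through the C5 hydroxyl with a trace of camphorsulfonic acid to 14.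

Step 5. The vinyl epoxy alcohol is labile towards titanium alkoxides and acid, and the dienyl carbinol may react sluggishly. The fallback replaces hydroxyl-directed titanium epoxidation by reagent-controlled dioxirane epoxidation of the protected alcohol; it sets out from 8 and comes back at 9. Alcohol 8 is silylated (Et3SiCl, imidazole, CH2Cl2) to (2S,3R,4E,6E,8R)-8-[(triethylsilyl)oxy]undeca-4,6,10-triene-2,3-diyl diacetate F7. Shi epoxidation (D-fructose-derived ketone, KHSO5, K2CO3 buffer, MeCN–dimethoxymethane–water, 0 °C) attacks the C6=C7 alkene, the C8=C9 alkene being deactivated by its allylic acetate, and gives (2S,3R,4E)-5-{(2R,3S)-3-[(1R)-1-[(triethylsilyl)oxy]but-3-en-1-yl]oxiran-2-yl}pent-4-ene-2,3-diyl diacetate F8. Buffered n-Bu4NF/AcOH in THF at 0 °C removes the silyl group to return 9.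

Step 3. The risks are over-homologation to the trienal, E/Z erosion and elimination of the γ-acetoxy group on heating. The fallback replaces direct formyl-olefination by olefination to an amide and chemoselective partial reduction; it sets out from 3 and comes back at 5. Horner–Wadsworth–Emmons reaction of 3 with diethyl {2-[methoxy(methyl)amino]-2-oxoethyl}phosphonate (LiCl, iPr2NEt, MeCN, rt) gives the dienyl Weinreb amide (2S,3R,4E,6E)-8-[methoxy(methyl)amino]-8-oxoocta-4,6-diene-2,3-diyl diacetate F9. Cp2Zr(H)Cl in THF at rt reduces the amide, not the acetates, to aldehyde 5.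

**Further compounds**
F1 | step 8 | (2S,3R,4E,6R,7R)-6-hydroxy-7-(methoxymethoxy)nona-4,8-diene-2,3-diyl diacetate | C=C[C@@H](OCOC)[C@H](O)/C=C/[C@@H](OC(C)=O)[C@H](C)OC(C)=O
F2 | step 8 | (2S,3R,4E,6R,7R)-6-methoxy-7-(methoxymethoxy)nona-4,8-diene-2,3-diyl diacetate | C=C[C@@H](OCOC)[C@H](OC)/C=C/[C@@H](OC(C)=O)[C@H](C)OC(C)=O
F3 | step 8 | (2S,3R,4E,6R,7R)-7-hydroxy-6-methoxynona-4,8-diene-2,3-diyl diacetate | C=C[C@@H](O)[C@H](OC)/C=C/[C@@H](OC(C)=O)[C@H](C)OC(C)=O
F4 | step 8 | (2S,3R,4E,6R,7S)-7-hydroxy-6-methoxy-7-[(2R)-oxiran-2-yl]hept-4-ene-2,3-diyl diacetate | C1O[C@H]1[C@@H](O)[C@H](OC)/C=C/[C@@H](OC(C)=O)[C@H](C)OC(C)=O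
F5 | step 8 | ethyl (5R,6R,7R,8E,10R,11S)-10,11-diacetoxy-5,6-dihydroxy-7-methoxydodec-8-en-2-ynoate | CCOC(=O)C#CC[C@@H](O)[C@@H](O)[C@H](OC)/C=C/[C@@H](OC(C)=O)[C@H](C)OC(C)=O
F6 | step 8 | ethyl (2Z,5R,6R,7R,8E,10R,11S)-10,11-diacetoxy-5,6-dihydroxy-7-methoxydodeca-2,8-dienoate | CCOC(=O)/C=C\C[C@@H](O)[C@@H](O)[C@H](OC)/C=C/[C@@H](OC(C)=O)[C@H](C)OC(C)=O
F7 | step 5 | (2S,3R,4E,6E,8R)-8-[(triethylsilyl)oxy]undeca-4,6,10-triene-2,3-diyl diacetate | C=CC[C@@H](O[Si](CC)(CC)CC)/C=C/C=C/[C@@H](OC(C)=O)[C@H](C)OC(C)=O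
F8 | step 5 | (2S,3R,4E)-5-{(2R,3S)-3-[(1R)-1-[(triethylsilyl)oxy]but-3-en-1-yl]oxiran-2-yl}pent-4-ene-2,3-diyl diacetate | C=CC[C@@H](O[Si](CC)(CC)CC)[C@H]1O[C@@H]1/C=C/[C@@H](OC(C)=O)[C@H](C)OC(C)=O
F9 | step 3 | (2S,3R,4E,6E)-8-[methoxy(methyl)amino]-8-oxoocta-4,6-diene-2,3-diyl diacetate | CON(C)C(=O)/C=C/C=C/[C@@H](OC(C)=O)[C@H](C)OC(C)=O
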